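A direct plan would cut the diaryl ether at the bond between the oxygen and ring B. The phenoxide of 2,3,4-tribromo-6-methoxyphenol A1 would be O-arylated, without a metal, by (2,4-dibromophenyl)(2,4,6-trimethoxyphenyl)iodonium tosylate A2. A2 would first have to be made from the aryl iodide by oxidation and capture of an electron-rich arene. Its weakest steps would be:
- the O-arylation of A1 by A2, because a weakly nucleophilic phenoxide flanked by Br and OMe would have to couple with an aryl group that carries its own ortho bromine, so the coupling would be slow and would compete with decomposition of the salt;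
- the preparation of A2, because the electron-poor, ortho-substituted iodoarene would oxidise sluggishly, and the step would add length and a discarded auxiliary arene but none of the target's complexity.

The proposed route would not arylate oxygen at all: ring B would be grown on the ether oxygen. Ethynyl ether 9 of the ring A phenol would undergo an inverse-electron-demand Diels–Alder reaction with 3,5-dibromo-2H-pyran-2-one 11, and loss of CO2 from the bridged lactone would leave the benzene ring. The step exploits the 1-oxy-2,4-dibromo pattern of ring B: C3–Br and C5–Br of the pyrone become C2'–Br and C4'–Br, and the polarised alkyne sets the oxygen-bearing carbon next to C3. Two C–C bonds and all of ring B would form in one metal-free operation, so neither an iodonium salt nor a congested C–O coupling would be needed.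

Key step: step 6

Assumption: the 2-bromovinyl ether 7 is drawn as its (Z) isomer; any (E) isomer formed alongside should converge on the same alkyne 9.

Step 1
Reactants: 1 guaiacol (2-methoxyphenol)
Product: 2 2,3,4-tribromo-6-methoxyphenol (4,5,6-tribromoguaiacol)
Conditions: Br2 (3.1 equiv), AcOH, 15 °C → 45 °C
Reagents that add atoms: bromine, BrBr
Why: Threefold electrophilic aromatic bromination, in which the free OH directs to its para and ortho carbons (C4, C6 of guaiacol) and the OMe to its para carbon (C5), while C3, activated only as an ortho position of OMe on a ring that by then carries three bromines, should stay untouched with the small excess used; no stereocentre is formed.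

Step 2
Reactants: 2 2,3,4-tribromo-6-methoxyphenol; 3 1,2-dibromoethane
Product: 4 1,2,3-tribromo-4-(2-bromoethoxy)-5-methoxybenzene
Conditions: 3 (5 equiv), K2CO3 (2 equiv), MeCN, 80 °C
Reagents that add atoms: none
Why: Williamson ether synthesis (SN2) at a primary bromide, in which the unhindered sp3 electrophile tolerates the di-ortho-substituted phenoxide and the excess of 3 suppresses double alkylation; no stereocentre is formed.

Step 3
Reactants: 4 1,2,3-tribromo-4-(2-bromoethoxy)-5-methoxybenzene
Product: 5 1,2,3-tribromo-4-(ethenyloxy)-5-methoxybenzene
Conditions: t-BuOK (1.3 equiv), THF, 0 °C → rt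
Reagents that add atoms: none
Why: E2 dehydrobromination of an aryl 2-bromoethyl ether, a standard entry to aryl vinyl ethers, in which the bulky alkoxide removes an O–CH2 proton anti to bromide and should leave the aryl bromides alone at this temperature; no stereocentre is formed.

Step 4
Reactants: 5 1,2,3-tribromo-4-(ethenyloxy)-5-methoxybenzene
Product: 9 1,2,3-tribromo-4-(ethynyloxy)-5-methoxybenzene, via 1,2-dibromoethyl ether 6 (not isolated), via (Z)-2-bromovinyl ether 7 (not isolated), via potassium aryloxyacetylide 8 (not isolated)
Conditions: Br2 (1.0 equiv), toluene, −78 °C; then KN(SiMe3)2 (3.2 equiv), THF–toluene, −78 °C → 0 °C; cold aq. NH4Cl; used at once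
Reagents that add atoms: none
Why: Bromine addition to the electron-rich enol ether double bond followed by two base-induced dehydrobrominations (the classical vinyl ether → 1,2-dibromoethyl ether → 2-bromovinyl ether → alkynyl ether sequence), in which the hindered silylamide should neither substitute at the α-bromo ether carbon nor exchange with an aryl bromide, the third equivalent of base holds the product as its potassium acetylide 8 until the cold quench, and the stereocentre of 6 is lost again in 7.

Step 5
Reactants: 10 coumalic acid (2-oxo-2H-pyran-5-carboxylic acid)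
Product: 11 3,5-dibromo-2H-pyran-2-one
Conditions: NBS (2.5 equiv), LiOAc (0.2 equiv), MeCN–H2O (9:1), rt
Reagents that add atoms: N-bromosuccinimide, O=C1CCC(=O)N1Br
Why: Catalytic Hunsdiecker-type bromodecarboxylation at C5 combined with electrophilic bromination at C3, the two nucleophilic carbons of the 2-pyranone ring, which is the established entry to this dibromopyrone; no stereocentre is formed.

Step 6
Reactants: 9 1,2,3-tribromo-4-(ethynyloxy)-5-methoxybenzene; 11 3,5-dibromo-2H-pyran-2-one
Product: 13 1,2,3-tribromo-4-(2,4-dibromophenoxy)-5-methoxybenzene (the target), via bridged lactone 12 (not isolated)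
Conditions: 11 (1.5 equiv), toluene (0.1 M), 80 °C → 110 °C, sealed tube, dark
Reagents that add atoms: none
Why: The electron-poor diene C3=C4–C5=C6 of pyrone 11 and the electron-rich alkyne of 9 should combine in an asynchronous inverse-electron-demand [4+2] cycloaddition to the 2-oxabicyclo[2.2.2]octa-5,7-dien-3-one 12, which then loses CO2 irreversibly by a retro-[4+2] reaction and leaves ring B aromatic. The closest known reaction type is the pyrone–alkyne benzannulation (Diels–Alder then CO2 extrusion, Alder–Rickert type), and this pyrone is known to add enol ethers in the same sense. Ring B is closed by intermolecular cycloaddition, the new bonds being C1'–C2' (alkyne O-bearing carbon to pyrone C3) and C5'–C6' (pyrone C6 to the alkyne CH terminus). No stereocentre remains in the product, since the two bridgehead centres of 12 vanish on aromatisation. The step needs one regiochemistry: the oxygen donor makes the CH terminus the nucleophilic carbon and C6 is the most electrophilic terminus of the pyrone, so the O-bearing carbon should end up next to C3–Br and give the 2,4-dibromo pattern (the reverse orientation would give the 3,5-dibromophenyl ether). All five C–Br bonds should survive because the conditions are neutral, thermal and metal-free.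

Compound list
1 | guaiacol (2-methoxyphenol) | COc1ccccc1O | starting material
2 | 2,3,4-tribromo-6-methoxyphenol (4,5,6-tribromoguaiacol) | COc1cc(Br)c(Br)c(Br)c1O | intermediate
3 | 1,2-dibromoethane | BrCCBr | starting material
4 | 1,2,3-tribromo-4-(2-bromoethoxy)-5-methoxybenzene | COc1cc(Br)c(Br)c(Br)c1OCCBr | intermediate
5 | 1,2,3-tribromo-4-(ethenyloxy)-5-methoxybenzene | COc1cc(Br)c(Br)c(Br)c1OC=C | intermediate
6 | 1,2,3-tribromo-4-(1,2-dibromoethoxy)-5-methoxybenzene (racemic) | COc1cc(Br)c(Br)c(Br)c1OC(Br)CBr | intermediate
7 | 1,2,3-tribromo-4-{[(Z)-2-bromoethenyl]oxy}-5-methoxybenzene | COc1cc(Br)c(Br)c(Br)c1O/C=C\Br | intermediate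
8 | potassium 2-(2,3,4-tribromo-6-methoxyphenoxy)ethyn-1-ide | COc1cc(Br)c(Br)c(Br)c1OC#[C-].[K+] | intermediate
9 | 1,2,3-tribromo-4-(ethynyloxy)-5-methoxybenzene | COc1cc(Br)c(Br)c(Br)c1OC#C | intermediate
10 | coumalic acid (2-oxo-2H-pyran-5-carboxylic acid) | O=C1C=CC(C(=O)O)=CO1 | starting material
11 | 3,5-dibromo-2H-pyran-2-one | O=C1OC=C(Br)C=C1Br | intermediate
12 | 4,7-dibromo-5-(2,3,4-tribromo-6-methoxyphenoxy)-2-oxabicyclo[2.2.2]octa-5,7-dien-3-one (racemic) | O=C1OC2C=C(Oc3c(OC)cc(Br)c(Br)c3Br)C1(Br)C=C2Br | intermediate
13 | 1,2,3-tribromo-4-(2,4-dibromophenoxy)-5-methoxybenzene | COc1cc(Br)c(Br)c(Br)c1Oc1ccc(Br)cc1Br | target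

Total step count: 6. Longest linear sequence: 5 steps (steps 1, 2, 3, 4 and 6); the pyrone 11 is made in step 5 on a side branch.

Steps most likely to fail, with fallbacks

(a) The cycloaddition of step 6.
- What may go wrong: an ynol ether whose oxygen sits on an electron-poor, hindered ring may add too slowly, the terminal alkyne may oligomerise on heating before it is captured, or some of the reverse orientation may form.
- Fallback: this returns to C–O bond formation, but on an activated ring. Setting out from 2, nucleophilic aromatic substitution on 2-bromo-1-fluoro-4-nitrobenzene with Cs2CO3 in DMSO at 90 °C should give 1,2,3-tribromo-4-(2-bromo-4-nitrophenoxy)-5-methoxybenzene F1. Reduction of the nitro group of F1 with Fe powder and NH4Cl in EtOH–H2O at 70 °C, which spares aryl bromides, should give 3-bromo-4-(2,3,4-tribromo-6-methoxyphenoxy)aniline F2. Diazotisation of F2 with NaNO2 in aq. HBr–AcOH at 0 °C should give 3-bromo-4-(2,3,4-tribromo-6-methoxyphenoxy)benzenediazonium bromide F3, and a Sandmeyer reaction of F3 with CuBr in aq. HBr at 60 °C would rejoin the route at 13.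

(b) The bromination and double elimination of step 4.
- What may go wrong: the second dehydrobromination may stall, the base may deprotonate the one ring A C–H next to bromine and trigger bromine migration or aryne formation, or the terminal ynol ether may polymerise during work-up.
- Fallback: this avoids the alkyne. Setting out from 5, the vinyl ether itself would be used as dienophile with 11 in toluene at 90 °C, a cycloaddition well known for enol ethers, to give 4,6-dibromo-8-(2,3,4-tribromo-6-methoxyphenoxy)-2-oxabicyclo[2.2.2]oct-5-en-3-one F4 as a racemic endo/exo mixture. Heating F4 with DDQ, 1.2 equiv, in chlorobenzene at 130 °C should extrude CO2 to give 1,2,3-tribromo-4-[(2,4-dibromocyclohexa-2,4-dien-1-yl)oxy]-5-methoxybenzene F5. The oxidant, present from the start, should dehydrogenate F5 before it can lose the phenol, rejoining the route at 13.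

(c) The elimination of step 3.
- What may go wrong: because the tribromomethoxyphenoxide is a good leaving group, fragmentation to the phenoxide, or substitution by the alkoxide, may compete with the wanted E2 reaction.
- Fallback: setting out from 2, a transfer vinylation with vinyl acetate, 2 equiv, catalysed by [Ir(cod)Cl]2 at 1 mol% in the presence of Na2CO3, 0.6 equiv, in toluene at 100 °C, would put the vinyl group on oxygen directly and rejoin the route at 5. It bypasses 4 and makes no new compound, so its line below is F0.

Further compounds
F1 | step 6 | 1,2,3-tribromo-4-(2-bromo-4-nitrophenoxy)-5-methoxybenzene | COc1cc(Br)c(Br)c(Br)c1Oc1ccc(cc1Br)[N+](=O)[O-]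
F2 | step 6 | 3-bromo-4-(2,3,4-tribromo-6-methoxyphenoxy)aniline | COc1cc(Br)c(Br)c(Br)c1Oc1ccc(N)cc1Br
F3 | step 6 | 3-bromo-4-(2,3,4-tribromo-6-methoxyphenoxy)benzenediazonium bromide | COc1cc(Br)c(Br)c(Br)c1Oc1ccc(cc1Br)[N+]#N.[Br-]
F4 | step 4 | 4,6-dibromo-8-(2,3,4-tribromo-6-methoxyphenoxy)-2-oxabicyclo[2.2.2]oct-5-en-3-one (racemic, endo/exo mixture) | O=C1OC2CC(Oc3c(OC)cc(Br)c(Br)c3Br)C1(Br)C=C2Br
F5 | step 4 | 1,2,3-tribromo-4-[(2,4-dibromocyclohexa-2,4-dien-1-yl)oxy]-5-methoxybenzene (racemic) | COc1cc(Br)c(Br)c(Br)c1OC1CC=C(Br)C=C1Br
F0 | step 3 | none | none
A1 | direct plan | 2,3,4-tribromo-6-methoxyphenol | COc1cc(Br)c(Br)c(Br)c1O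
A2 | direct plan | (2,4-dibromophenyl)(2,4,6-trimethoxyphenyl)iodonium 4-methylbenzenesulfonate | COc1cc(OC)c([I+]c2ccc(Br)cc2Br)c(OC)c1.Cc1ccc(cc1)S(=O)(=O)[O-]
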